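The pyranone ring (ring C) of the flavonol carries an acyloin in enol form: the C4 carbonyl and the C3 hydroxyl make the target the enol of a 2-arylchromane-3,4-dione. The route therefore disconnects C3–C4 and forms it by a carbene-catalysed intramolecular benzoin reaction, which joins two formyl carbons with reversed polarity at one of them, closes ring C and installs the C3 oxygen in one operation. The cyclisation precursor is an O-tethered dialdehyde: a fully substituted 2-aryloxybenzaldehyde (ring A, from syringol) whose ether oxygen bears a 1-aryl-2-oxoethyl arm (ring B, from homoprotocatechuic acid). Oxidation and hydrogenolysis finish the synthesis.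

Key step: step 11

Assumption: the target is planar and has no stereocentre, so there is no enantiomer to select; the stereocentres of intermediates 12–17 are racemic and disappear when ring C becomes aromatic in step 12.

Step 1
Reactants: 1 2,6-dimethoxyphenol (syringol)
Product: 2 2-(benzyloxy)-1,3-dimethoxybenzene
Conditions: BnBr, K2CO3, DMF, 60 °C
Reagents that add atoms: benzyl bromide, BrCc1ccccc1
Why: Williamson etherification caps the oxygen that becomes the 7-OH, and as a flanked, twisted benzyl ether it no longer directs substitution para to itself.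

Step 2
Reactants: 2 2-(benzyloxy)-1,3-dimethoxybenzene
Product: 3 3-(benzyloxy)-1,5-dibromo-2,4-dimethoxybenzene
Conditions: NBS (2.1 equiv), MeCN, 0 °C to rt, dark
Reagents that add atoms: N-bromosuccinimide, O=C1CCC(=O)N1Br
Why: Electrophilic aromatic bromination should enter twice at the positions that are ortho to one methoxy group and para to the other, while the remaining C–H is meta to both methoxy groups and is then flanked by two bromines.

Step 3
Reactants: 3 3-(benzyloxy)-1,5-dibromo-2,4-dimethoxybenzene
Product: 5 5-(benzyloxy)-4,6-dimethoxybenzene-1,3-diol, via bis-pinacolboronate 4 (not isolated)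
Conditions: B2pin2 (2.6 equiv), PdCl2(dppf) (5 mol %), KOAc, 1,4-dioxane, 90 °C; then 30% aq H2O2, THF, 0 °C to rt; mildly acidic work-up under argon
Reagents that add atoms: bis(pinacolato)diboron, CC1(C)OB(OC1(C)C)B1OC(C)(C)C(C)(C)O1 (boronate groups of 4 only); hydrogen peroxide, OO (oxygen of both new OH groups)
Why: Double Miyaura borylation followed by ipso oxidation of the C–B bonds (1,2-aryl shift from boron to oxygen) turns both C–Br bonds into C–OH at the same carbons and avoids hot hydroxide on a very electron-rich ring.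

Step 4
Reactants: 5 5-(benzyloxy)-4,6-dimethoxybenzene-1,3-diol
Product: 7 4-(benzyloxy)-2,6-dihydroxy-3,5-dimethoxybenzaldehyde, via aryl iminium chloride 6 (not isolated)
Conditions: POCl3, DMF, MeCN, 0 °C to rt; then H2O, 50 °C
Reagents that add atoms: N,N-dimethylformamide, CN(C)C=O (formyl carbon); phosphoryl chloride, O=P(Cl)(Cl)Cl (chloride of 6 only); water, O (carbonyl oxygen of 7)
Why: Vilsmeier–Haack formylation can only occur at the single remaining ring C–H, which is activated by two ortho hydroxyls and the para benzyloxy group, so regiochemistry is not in question.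

Step 5
Reactants: 7 4-(benzyloxy)-2,6-dihydroxy-3,5-dimethoxybenzaldehyde
Product: 8 4,6-bis(benzyloxy)-2-hydroxy-3,5-dimethoxybenzaldehyde
Conditions: BnBr (1.05 equiv), K2CO3 (1.1 equiv), DMF, 0 °C to rt
Reagents that add atoms: benzyl bromide, BrCc1ccccc1
Why: Williamson mono-etherification of a bis-phenol with two equivalent hydroxyls should stop after one alkylation, because the remaining hydroxyl is held in a hydrogen bond to the formyl oxygen and is much less nucleophilic.

Step 6
Reactants: 9 3,4-dihydroxyphenylacetic acid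
Product: 10 benzyl 2-[3,4-bis(benzyloxy)phenyl]acetate
Conditions: BnBr (3.3 equiv), K2CO3, DMF, 60 °C, N2
Reagents that add atoms: benzyl bromide, BrCc1ccccc1
Why: Exhaustive Williamson O-alkylation of both phenols and the carboxylate gives the protected ester in one operation; the ester alkoxy group is lost later, so its identity is immaterial.

Step 7
Reactants: 10 benzyl 2-[3,4-bis(benzyloxy)phenyl]acetate
Product: 12 benzyl rac-2-bromo-2-[3,4-bis(benzyloxy)phenyl]acetate, via silyl ketene acetal 11 (not isolated)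
Conditions: LiHMDS, TMSCl, THF, −78 °C; then NBS, −78 to 0 °C; used crude
Reagents that add atoms: chlorotrimethylsilane, C[Si](C)(C)Cl (silyl group of 11 only); N-bromosuccinimide, O=C1CCC(=O)N1Br
Why: Electrophilic α-bromination of an ester through its silyl ketene acetal is an ionic process and so spares the benzylic CH2 groups of the ethers, which radical bromination would attack; the new centre is racemic.

Step 8
Reactants: 8 4,6-bis(benzyloxy)-2-hydroxy-3,5-dimethoxybenzaldehyde; 12 benzyl rac-2-bromo-2-[3,4-bis(benzyloxy)phenyl]acetate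
Product: 13 benzyl rac-2-[3,5-bis(benzyloxy)-2-formyl-4,6-dimethoxyphenoxy]-2-[3,4-bis(benzyloxy)phenyl]acetate
Conditions: K2CO3, DMF, rt
Reagents that add atoms: none
Why: Williamson SN2 displacement of an activated benzylic α-bromo ester (no β-hydrogen, so no elimination) by the salicylaldehyde phenoxide forms the aryl ether, and room temperature keeps the acidic α-C–H from aldol closure onto the ortho formyl group.

Step 9
Reactants: 13 benzyl rac-2-[3,5-bis(benzyloxy)-2-formyl-4,6-dimethoxyphenoxy]-2-[3,4-bis(benzyloxy)phenyl]acetate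
Product: 14 rac-2-[3,5-bis(benzyloxy)-2-(hydroxymethyl)-4,6-dimethoxyphenoxy]-2-[3,4-bis(benzyloxy)phenyl]ethan-1-ol
Conditions: LiAlH4, THF, 0 °C
Reagents that add atoms: none
Why: Hydride reduction takes ester and aryl aldehyde together to the diol, because a partial ester-to-aldehyde reduction could not spare the aryl aldehyde.

Step 10
Reactants: 14 rac-2-[3,5-bis(benzyloxy)-2-(hydroxymethyl)-4,6-dimethoxyphenoxy]-2-[3,4-bis(benzyloxy)phenyl]ethan-1-ol
Product: 15 rac-4,6-bis(benzyloxy)-2-{1-[3,4-bis(benzyloxy)phenyl]-2-oxoethoxy}-3,5-dimethoxybenzaldehyde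
Conditions: Dess–Martin periodinane (2.6 equiv), NaHCO3, CH2Cl2, 0 °C to rt; aqueous Na2S2O3/NaHCO3 work-up, used at once without chromatography
Reagents that add atoms: none
Why: Dess–Martin oxidation converts both primary alcohols to aldehydes under buffered, base-free conditions without over-oxidation, so the easily enolised α-aryl-α-aryloxy aldehyde is generated only immediately before use.

Step 11
Reactants: 15 rac-4,6-bis(benzyloxy)-2-{1-[3,4-bis(benzyloxy)phenyl]-2-oxoethoxy}-3,5-dimethoxybenzaldehyde
Product: 16 rac-trans-5,7-bis(benzyloxy)-2-[3,4-bis(benzyloxy)phenyl]-3-hydroxy-6,8-dimethoxychroman-4-one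
Conditions: 2-(pentafluorophenyl)-6,7-dihydro-5H-pyrrolo[2,1-c][1,2,4]triazol-2-ium tetrafluoroborate (15 mol %), iPr2NEt (20 mol %), THF (0.02 M), rt, argon
Reagents that add atoms: none
Why: The free triazolylidene adds to a formyl group to give a Breslow (enaminol) intermediate, the acyl-anion equivalent, which attacks the second formyl group across the ether tether; proton transfer and loss of the carbene release the α-hydroxy ketone. This is the aldehyde-acceptor counterpart of the established carbene-catalysed intramolecular crossed benzoin that converts O-tethered salicylaldehyde ketones into 3-hydroxychroman-4-ones. Ring C closes in a 6-exo-trig mode, the nucleophilic carbon attacking a C=O that lies outside the forming ring. C3 is the only new stereocentre and is set relative to the existing racemic C2 centre under thermodynamic control, because C3–H exchanges through the enediol and aryl and hydroxyl end up trans-diequatorial; the configuration is without consequence, since both centres vanish in step 12. The step needs chemoselectivity for the intramolecular benzoin over intermolecular benzoin, over aldol reaction of the C2–H aldehyde and over expulsion of the aryloxide from the Breslow intermediate of the aliphatic aldehyde; the 1,5-relationship of the formyl groups, high dilution, a catalytic weak amine base and an electron-poor N-aryl triazolium are chosen to secure it. Regiochemistry needs no control: the aryl ketone shown arises directly when the aryl aldehyde is the donor, the isomeric 4-hydroxy-3-ketone from the other donor should converge on it through the same enediol, and both give one dione on oxidation.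

Step 12
Reactants: 16 rac-trans-5,7-bis(benzyloxy)-2-[3,4-bis(benzyloxy)phenyl]-3-hydroxy-6,8-dimethoxychroman-4-one
Product: 18 5,7-bis(benzyloxy)-2-[3,4-bis(benzyloxy)phenyl]-3-hydroxy-6,8-dimethoxy-4H-chromen-4-one, via chromane-3,4-dione 17 (not isolated)
Conditions: Dess–Martin periodinane (1.3 equiv), NaHCO3, CH2Cl2, rt
Reagents that add atoms: none
Why: Dess–Martin oxidation of the α-hydroxy ketone gives the 1,2-dione, whose C2–H (benzylic, next to a carbonyl and an ether oxygen) should shift at once to give the aromatic 3-hydroxy-4-pyranone, removing both stereocentres.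

Step 13
Reactants: 18 5,7-bis(benzyloxy)-2-[3,4-bis(benzyloxy)phenyl]-3-hydroxy-6,8-dimethoxy-4H-chromen-4-one
Product: 19 3,5,7,3',4'-pentahydroxy-6,8-dimethoxyflavone
Conditions: H2 (1 atm), 10% Pd/C, THF–MeOH, rt; work-up under argon
Reagents that add atoms: none
Why: Catalytic hydrogenolysis should cleave the four aryl benzyl ethers, while the methyl ethers and the C2=C3 bond of the aromatic pyranone are not touched at ambient pressure.

Compound list
1 | 2,6-dimethoxyphenol (syringol) | COc1cccc(OC)c1O | starting material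
2 | 2-(benzyloxy)-1,3-dimethoxybenzene | COc1cccc(OC)c1OCc1ccccc1 | intermediate
3 | 3-(benzyloxy)-1,5-dibromo-2,4-dimethoxybenzene | COc1c(Br)cc(Br)c(OC)c1OCc1ccccc1 | intermediate
4 | 2,2'-[5-(benzyloxy)-4,6-dimethoxy-1,3-phenylene]bis(4,4,5,5-tetramethyl-1,3,2-dioxaborolane) | COc1c(B2OC(C)(C)C(C)(C)O2)cc(B2OC(C)(C)C(C)(C)O2)c(OC)c1OCc1ccccc1 | intermediate (not isolated)
5 | 5-(benzyloxy)-4,6-dimethoxybenzene-1,3-diol | COc1c(O)cc(O)c(OC)c1OCc1ccccc1 | intermediate
6 | N-[4-(benzyloxy)-2,6-dihydroxy-3,5-dimethoxybenzylidene]-N-methylmethanaminium chloride | C[N+](C)=Cc1c(O)c(OC)c(OCc2ccccc2)c(OC)c1O.[Cl-] | intermediate (not isolated)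
7 | 4-(benzyloxy)-2,6-dihydroxy-3,5-dimethoxybenzaldehyde | O=Cc1c(O)c(OC)c(OCc2ccccc2)c(OC)c1O | intermediate
8 | 4,6-bis(benzyloxy)-2-hydroxy-3,5-dimethoxybenzaldehyde | O=Cc1c(O)c(OC)c(OCc2ccccc2)c(OC)c1OCc1ccccc1 | intermediate
9 | 3,4-dihydroxyphenylacetic acid | OC(=O)Cc1ccc(O)c(O)c1 | starting material
10 | benzyl 2-[3,4-bis(benzyloxy)phenyl]acetate | O=C(Cc1ccc(OCc2ccccc2)c(OCc2ccccc2)c1)OCc1ccccc1 | intermediate
11 | benzyl trimethylsilyl ketene acetal of 10, {[1-(benzyloxy)-2-[3,4-bis(benzyloxy)phenyl]ethenyl]oxy}trimethylsilane (E/Z mixture, geometry without consequence) | C[Si](C)(C)OC(OCc1ccccc1)=Cc1ccc(OCc2ccccc2)c(OCc2ccccc2)c1 | intermediate (not isolated)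
12 | benzyl rac-2-bromo-2-[3,4-bis(benzyloxy)phenyl]acetate (racemic) | O=C(OCc1ccccc1)C(Br)c1ccc(OCc2ccccc2)c(OCc2ccccc2)c1 | intermediate
13 | benzyl rac-2-[3,5-bis(benzyloxy)-2-formyl-4,6-dimethoxyphenoxy]-2-[3,4-bis(benzyloxy)phenyl]acetate (racemic) | O=Cc1c(OC(C(=O)OCc2ccccc2)c2ccc(OCc3ccccc3)c(OCc3ccccc3)c2)c(OC)c(OCc2ccccc2)c(OC)c1OCc1ccccc1 | intermediate
14 | rac-2-[3,5-bis(benzyloxy)-2-(hydroxymethyl)-4,6-dimethoxyphenoxy]-2-[3,4-bis(benzyloxy)phenyl]ethan-1-ol (racemic) | OCc1c(OC(CO)c2ccc(OCc3ccccc3)c(OCc3ccccc3)c2)c(OC)c(OCc2ccccc2)c(OC)c1OCc1ccccc1 | intermediate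
15 | rac-4,6-bis(benzyloxy)-2-{1-[3,4-bis(benzyloxy)phenyl]-2-oxoethoxy}-3,5-dimethoxybenzaldehyde (racemic) | O=CC(Oc1c(OC)c(OCc2ccccc2)c(OC)c(OCc2ccccc2)c1C=O)c1ccc(OCc2ccccc2)c(OCc2ccccc2)c1 | intermediate
16 | rac-trans-5,7-bis(benzyloxy)-2-[3,4-bis(benzyloxy)phenyl]-3-hydroxy-6,8-dimethoxychroman-4-one (racemic; the 2R,3R enantiomer is drawn) | c1ccc(cc1)COc1ccc(cc1OCc1ccccc1)[C@@H]1[C@@H](O)C(=O)c2c(OCc3ccccc3)c(OC)c(OCc3ccccc3)c(OC)c2O1 | intermediate
17 | rac-5,7-bis(benzyloxy)-2-[3,4-bis(benzyloxy)phenyl]-6,8-dimethoxychromane-3,4-dione (racemic) | O=C1C(=O)c2c(OCc3ccccc3)c(OC)c(OCc3ccccc3)c(OC)c2OC1c1ccc(OCc2ccccc2)c(OCc2ccccc2)c1 | intermediate (not isolated)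
18 | 5,7-bis(benzyloxy)-2-[3,4-bis(benzyloxy)phenyl]-3-hydroxy-6,8-dimethoxy-4H-chromen-4-one | COc1c(OCc2ccccc2)c(OC)c2oc(-c3ccc(OCc4ccccc4)c(OCc4ccccc4)c3)c(O)c(=O)c2c1OCc1ccccc1 | intermediate
19 | 3,5,7,3',4'-pentahydroxy-6,8-dimethoxyflavone (achiral) | COc1c(O)c(OC)c2oc(-c3ccc(O)c(O)c3)c(O)c(=O)c2c1O | target

Total step count: 13 steps.
Longest linear sequence: 11 steps (steps 1–5 and 8–13); the ring-B arm adds steps 6 and 7.

Steps most likely to fail

1. Step 11 (key step). The carbene may add mainly to the aliphatic formyl group, and the resulting Breslow intermediate may eject the ring-A aryloxide instead of cyclising, which cuts the tether. Base-induced enolisation at C2–H may also lead to aldol closure onto the aryl aldehyde or to oligomers. The fallback builds ring C by established flavone chemistry; it sets out from 8 and comes back at 18. Addition of MeMgBr (2.2 equiv, THF, 0 °C) to 8 should give rac-1-[4,6-bis(benzyloxy)-2-hydroxy-3,5-dimethoxyphenyl]ethan-1-ol F1, and MnO2 (CH2Cl2, rt) should oxidise it to 1-[4,6-bis(benzyloxy)-2-hydroxy-3,5-dimethoxyphenyl]ethan-1-one F2. Claisen–Schmidt condensation with commercial 3,4-bis(benzyloxy)benzaldehyde (KOH, EtOH, rt) should give (E)-1-[4,6-bis(benzyloxy)-2-hydroxy-3,5-dimethoxyphenyl]-3-[3,4-bis(benzyloxy)phenyl]prop-2-en-1-one F3. Oxidative cyclisation (cat. I2, DMSO, 120 °C) should give 5,7-bis(benzyloxy)-2-[3,4-bis(benzyloxy)phenyl]-6,8-dimethoxy-4H-chromen-4-one F4. Epoxidation of the C2=C3 bond with dimethyldioxirane (acetone–CH2Cl2, 0 °C) should give rac-5,7-bis(benzyloxy)-2-[3,4-bis(benzyloxy)phenyl]-2,3-epoxy-6,8-dimethoxychroman-4-one F5, which cat. p-TsOH should open and tautomerise to 18. Steps 6–12 are then not needed.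

2. Step 3. The second borylation may stall or give way to protodebromination, and the very electron-rich resorcinol may degrade oxidatively during the peroxide treatment or on isolation. The fallback never liberates the resorcinol; it sets out from 3 and comes back at 8. Ullmann-type double C–O coupling of 3 with benzyl alcohol (CuI, 3,4,7,8-tetramethyl-1,10-phenanthroline, Cs2CO3, toluene, 110 °C) should give 1,3,5-tris(benzyloxy)-2,4-dimethoxybenzene F6. Vilsmeier–Haack formylation at its only ring C–H (POCl3, DMF, 60 °C) should proceed through N-[2,4,6-tris(benzyloxy)-3,5-dimethoxybenzylidene]-N-methylmethanaminium chloride F7 and, after aqueous NaOAc, give 2,4,6-tris(benzyloxy)-3,5-dimethoxybenzaldehyde F8. Chelation-controlled mono-debenzylation ortho to the formyl group (MgBr2·OEt2, toluene–Et2O, reflux) should then give 8, which also removes the need for the selective monobenzylation of step 5.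

3. Step 8. The electron-rich benzylic bromide may ionise and solvolyse before the hindered, hydrogen-bonded phenoxide attacks, and the basic medium may trigger aldol closure of the product's acidic α-C–H onto the ortho formyl group. The fallback forms the same C–O bond without base or halide; it sets out from 10 (with 8 as partner) and comes back at 13. Regitz diazo transfer to 10 (p-acetamidobenzenesulfonyl azide, DBU, MeCN, rt) should give benzyl 2-diazo-2-[3,4-bis(benzyloxy)phenyl]acetate F9. Rh2(OAc)4-catalysed O–H insertion of its carbenoid into phenol 8 (1 mol %, CH2Cl2, rt, slow addition of the diazo ester) should give 13, so that bromide 12 and step 7 are bypassed.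

Further compounds
F1 | step 11 | rac-1-[4,6-bis(benzyloxy)-2-hydroxy-3,5-dimethoxyphenyl]ethan-1-ol (racemic) | CC(O)c1c(O)c(OC)c(OCc2ccccc2)c(OC)c1OCc1ccccc1
F2 | step 11 | 1-[4,6-bis(benzyloxy)-2-hydroxy-3,5-dimethoxyphenyl]ethan-1-one | CC(=O)c1c(O)c(OC)c(OCc2ccccc2)c(OC)c1OCc1ccccc1
F3 | step 11 | (E)-1-[4,6-bis(benzyloxy)-2-hydroxy-3,5-dimethoxyphenyl]-3-[3,4-bis(benzyloxy)phenyl]prop-2-en-1-one | O=C(/C=C/c1ccc(OCc2ccccc2)c(OCc2ccccc2)c1)c1c(O)c(OC)c(OCc2ccccc2)c(OC)c1OCc1ccccc1
F4 | step 11 | 5,7-bis(benzyloxy)-2-[3,4-bis(benzyloxy)phenyl]-6,8-dimethoxy-4H-chromen-4-one | COc1c(OCc2ccccc2)c(OC)c2oc(-c3ccc(OCc4ccccc4)c(OCc4ccccc4)c3)cc(=O)c2c1OCc1ccccc1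
F5 | step 11 | rac-5,7-bis(benzyloxy)-2-[3,4-bis(benzyloxy)phenyl]-2,3-epoxy-6,8-dimethoxychroman-4-one (racemic, cis-fused oxirane; one enantiomer drawn) | COc1c(OCc2ccccc2)c(OC)c2O[C@]3(c4ccc(OCc5ccccc5)c(OCc5ccccc5)c4)O[C@@H]3C(=O)c2c1OCc1ccccc1
F6 | step 3 | 1,3,5-tris(benzyloxy)-2,4-dimethoxybenzene | COc1c(OCc2ccccc2)cc(OCc2ccccc2)c(OC)c1OCc1ccccc1
F7 | step 3 | N-[2,4,6-tris(benzyloxy)-3,5-dimethoxybenzylidene]-N-methylmethanaminium chloride | C[N+](C)=Cc1c(OCc2ccccc2)c(OC)c(OCc2ccccc2)c(OC)c1OCc1ccccc1.[Cl-]
F8 | step 3 | 2,4,6-tris(benzyloxy)-3,5-dimethoxybenzaldehyde | O=Cc1c(OCc2ccccc2)c(OC)c(OCc2ccccc2)c(OC)c1OCc1ccccc1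
F9 | step 8 | benzyl 2-diazo-2-[3,4-bis(benzyloxy)phenyl]acetate | [N-]=[N+]=C(C(=O)OCc1ccccc1)c1ccc(OCc2ccccc2)c(OCc2ccccc2)c1
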